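**Assumption:** Gnetupendin B has no sp³ stereocentres, so "single enantiomer" is moot. The only stereo-element is the E-stilbene alkene, which is set in the last step. I also assume 5-bromoresorcinol, protocatechuic acid and 4-vinylguaiacol are purchasable.

## Retrosynthetic overview
1. Target **1** comes from a late-stage, E-selective Mizoroki–Heck coupling of bromodiarylmethane **2** with 4-vinylguaiacol **3**. All phenols are left free, so the route needs no protecting groups.
2. Diarylmethane **2** comes from ionic hydrogenation of benzophenone **4**. This avoids the poly-benzylation and C2/C4 regiochemistry problems of a direct Friedel–Crafts benzylation.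
3. Benzophenone **4** comes from BF3-mediated Friedel–Crafts (Hoesch-type) acylation of 5-bromoresorcinol **5** with protocatechuic acid **6**. The acylation occurs ortho to Br and OH and para to the other OH, which fixes the 1,2,3,5-pattern on ring A.
4. No ring is built. All three arenes are purchased, and the bonds form in the order Ar–C(=O)–Ar, then C=O→CH2, then Ar–CH=CH–Ar.

## Route

**Step 1**
Reactants: **5** 5-bromoresorcinol (5-bromobenzene-1,3-diol); **6** protocatechuic acid (3,4-dihydroxybenzoic acid)
Product: **4** (2-bromo-4,6-dihydroxyphenyl)(3,4-dihydroxyphenyl)methanone
Conditions: BF3·OEt2 (neat, about 10 equiv), 90 °C, 5 h; pour into ice-water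
Reagents that add atoms: none (BF3·OEt2 is only the Lewis acid and dehydrating medium; the acyl group comes from 6)
Why: Friedel–Crafts (Hoesch-type) acylation of a resorcinol, with the acid activated as its BF3 complex. The site is intrinsic: C4 is ortho to one OH and para to the other, while the C2 position between the two OH groups is disfavoured. The same pattern gives orcacetophenone from orcinol. The product ketone deactivates ring A and prevents over-acylation, and the catechol ring is untouched because 6 acts only as the acyl donor.

**Step 2**
Reactant: **4**
Product: **2** 4-[(2-bromo-4,6-dihydroxyphenyl)methyl]benzene-1,2-diol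
Conditions: Et3SiH (4 equiv), TFA, 0 °C to 50 °C, 6 h
Reagents that add atoms: none (the silane supplies only hydride, which ends up as C–H)
Why: Kursanov–Parnes ionic hydrogenation. The ortho/para-hydroxylated diaryl ketone is protonated to a strongly stabilised diarylcarbinyl cation, which is trapped by hydride and then by a second hydride after loss of water, giving CH2. Ar–Br and the free phenols survive, and no stereocentre is involved. This step is done before the alkene exists because the electron-rich stilbene would not survive Et3SiH/TFA.

**Step 3**
Reactants: **2**; **3** 4-vinylguaiacol (2-methoxy-4-vinylphenol)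
Product: **1** Gnetupendin B
Conditions: Pd(OAc)2 (5 mol%), P(o-tol)3 (10 mol%), Et3N (5 equiv), DMF, 100 °C, 18 h, degassed, under Ar
Reagents that add atoms: none (the only other reactant, 3, is numbered; HBr is lost as Et3N·HBr)
Why: Mizoroki–Heck reaction. Oxidative addition into Ar–Br, 2,1-syn-carbopalladation of the styrene so that Ar adds to the terminal carbon, then syn β-H elimination from the conformer with the two aryl groups anti. This sets the E-alkene (>95:5). The ortho-CH2Ar group is only a single ortho substituent and does not block the coupling. Free phenols are tolerated because Et3N only forms phenolate ion pairs, and Pd(0)/phosphine is not poisoned under rigorously degassed conditions, which also keeps the catechol from oxidising.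

**Final check against the target SMILES**
- **Ring A:** the CH2 carbon has OH on one ortho carbon and the new vinyl on the other, OH on the carbon para to the CH2 carbon, and H at the other two positions. This matches c2cc(O)cc(O)c2C.
- **Ring B:** 4-OH, 3-OMe with the vinyl para to OH, from 3, matching COc1cc(...)ccc1O.
- **Ring C:** 3,4-dihydroxybenzyl, as in Cc2ccc(O)c(O)c2.
- **Formulae:**
  - Step 1: C6H5BrO2 + C7H6O4 − H2O = C13H9BrO5.
  - Step 2: C13H11BrO4.
  - Step 3: C13H11BrO4 + C9H10O2 − HBr = C22H20O6, which is the formula of 1.
- **Stereochemistry:** the E-alkene is set in the last step and nothing follows it.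

## Compound list
| # | Name | SMILES | Role |
|---|---|---|---|
| 1 | Gnetupendin B, (E)-5-[2-(3,4-dihydroxybenzyl)-3,5-dihydroxystyryl]-2-methoxyphenol | COc1cc(/C=C/c2cc(O)cc(O)c2Cc2ccc(O)c(O)c2)ccc1O | target |
| 2 | 4-[(2-bromo-4,6-dihydroxyphenyl)methyl]benzene-1,2-diol | Oc1ccc(Cc2c(O)cc(O)cc2Br)cc1O | intermediate |
| 3 | 4-vinylguaiacol (2-methoxy-4-vinylphenol) | COc1cc(C=C)ccc1O | starting material |
| 4 | (2-bromo-4,6-dihydroxyphenyl)(3,4-dihydroxyphenyl)methanone | O=C(c1ccc(O)c(O)c1)c1c(O)cc(O)cc1Br | intermediate |
| 5 | 5-bromoresorcinol | Oc1cc(O)cc(Br)c1 | starting material |
| 6 | protocatechuic acid | OC(=O)c1ccc(O)c(O)c1 | starting material |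

**Total steps:** 3. **Longest linear sequence:** 3 (5 → 4 → 2 → 1).

## Three steps most likely to fail
1. **Step 3 (Heck on an unprotected polyphenolic bromide).** Risks are slow oxidative addition into an electron-rich phenolate arene, catechol oxidation, and styrene polymerisation.
   Fallback: peracetylate 2 (Ac2O, pyridine), couple with 4-acetoxy-3-methoxystyrene under Heck conditions with NaOAc instead of Et3N, then remove the acetates with K2CO3/MeOH under Ar. This trades the protecting-group-free design for a protected one.
2. **Step 1 (regioselectivity and yield of the acylation).** The acylation is ortho to Br, so steric hindrance and the competing 2,6-dihydroxy isomer may lower the yield.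
   Fallback: Vilsmeier formylation of 5-bromoresorcinol to 2-bromo-4,6-dihydroxybenzaldehyde and O-benzylation, then addition of 3,4-bis(benzyloxy)phenylmagnesium bromide and Et3SiH/TFA deoxygenation. The Heck reaction and BCl3/pentamethylbenzene debenzylation follow. This is a different C–C bond-forming logic based on organometallic addition.
3. **Step 2 (ionic hydrogenation).** The strongly H-bonded polyhydroxybenzophenone may resist reduction, or the diarylcarbinyl cation may oligomerise by Friedel–Crafts reaction.
   Fallback: reduce with NaBH4 in refluxing aqueous NaOH/EtOH, which goes through the o/p-quinone methide and hydride capture, instead of the silane/cation pathway.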